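## The problem

The target (19) is an isoflavan quinone: a 2,3-dimethoxy-1,4-benzoquinone (ring B in oxidised form) bonded through C1' to C3 of a 6,7-dimethoxychroman (ring A fused to the pyran O1–C2–C3–C4). Its only stereocentre is C3, an (S)-configured methine flanked by two methylenes (C2 on O1, C4 on ring A) and the quinone carbon. Nothing else in the molecule can relay chirality to C3, so a reagent or catalyst must set it. The quinone is the fragile part. It is an electrophile, and the C3–H bond is gamma to the C5' carbonyl through the C1'=C6' double bond, so base would tautomerise it to a quinone methide and erase the stereocentre. The quinone therefore has to appear last, near neutral pH. Ring A is a 1,2,4-trioxygenated benzene that strong one-electron oxidants would also convert into a quinone, so the last oxidation must recognise ring B by a free phenol rather than by oxidative demethylation. The key step is possible because C3 carries an aryl group (C1'), a benzylic methylene (C4) and an oxygen-bearing methylene (C2). That pattern can be assembled on boron: C3 is the carbamate carbon of a ring A 2-arylethanol, ring B arrives as the migrating group of an arylboronic ester, and C2 is inserted as a one-carbon unit whose C–B bond later becomes C2–O1. Ring B helps as well: its bond to C3 lies meta to the future phenol oxygen, which is the only C–H of silyl ether 8 without an ortho neighbour, and the phenol keeps a free para position for quinone formation.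

## Retrosynthesis

**19 to 18.** The last bond made is the C2'=O bond para to the ring B phenol, so 19 is traced to phenol 18. Carrying a protected hydroquinone instead would put an ortho substituent on the aryl group that must migrate in the key step and add protecting-group steps. Oxidative demethylation of a fully methylated ring B could not distinguish it from the more electron-rich ring A. Phenol 18 is a stable, non-electrophilic arene whose stereocentre has no acidifying neighbour. The forward reaction must turn a para-unsubstituted phenol into the para-quinone at near-neutral pH and leave an aryl ether ring alone.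

**18 to 17 to 16.** The pyran ring is opened at O1–C2, giving triol 17 and, behind it, the bis(silyl ether) 16. Forming C8a–O1 by metal-catalysed etherification would need a ring A halide, which would not survive the organolithium chemistry earlier in the route. Closing C4–C4a by electrophilic substitution would raise a regiochemical question on ring A. The O1–C2 cut turns the bicycle into an acyclic 2,3-diarylpropanol. The forward step is an intramolecular etherification at a primary carbon under neutral conditions, and only the ring A phenol can reach that carbon.

**16 to 15.** The C2–O bond is exchanged for a C2–B bond, giving pinacol boronic ester 15. This costs nothing stereochemically, since oxidation occurs at C2 and not at C3. It makes C3 a carbon that was attached to a boron-bearing carbon, which is what a one-carbon homologation of a boronic ester produces.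

**15 to 6, 9 and 10 (key disconnection).** Two bonds to C3 are cut: C3–C1' and C2–C3. C3 becomes the carbamate carbon of carbamate 6, ring B becomes arylboronic ester 9, and C2 comes from bromochloromethane 10. An auxiliary-based enolate alkylation would form C3–C4 instead, but it needs a ring B arylacetic acid that is not available by simple C–H functionalisation, and it adds steps to attach and remove the auxiliary. Placing the carbamate on a ring B benzylic carbon and migrating a ring A benzyl group would pass through a configurationally labile benzylic organolithium. The chosen cut uses a non-benzylic alpha-oxygenated organolithium, which holds its configuration at −78 °C. Three achiral fragments replace a molecule with a stereocentre. The forward step needs enantiotopic deprotonation next to the carbamate oxygen and two stereospecific 1,2-shifts, run without isolating the sensitive benzylic boronic ester 13.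

**6 to 5 to 3 to 2 to 1.** Carbamate 6 comes from alcohol 5. Its two-carbon chain is obtained from styrene 3 by anti-Markovnikov hydroboration. Styrene 3 comes from aldehyde 2 by methylenation, and 2 from the commercial salicylaldehyde 1 by silylation. Building the chain from the aldehyde avoids an allylation, Claisen rearrangement and oxidative cleavage sequence on a very electron-rich arene. The bulky triisopropylsilyl ether masks the phenol and shields the ring C–H between two oxygens from the lithium base.

**9 to 8 to 7.** The C–B bond of 9 is cut back to a C–H bond of silyl ether 8, made from 2,3-dimethoxyphenol 7. Electrophilic substitution of 7 would go ortho or para to oxygen, never to the position needed. Sterically governed iridium-catalysed borylation goes to the one C–H with no ortho substituent, which is the right one.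

## Roads not taken

**Alternative 1:** The cut is C3–C1' together with a temporary C4–O bond, turning the isoflavan into a pterocarpan. 6,7-Dimethoxy-2H-chromene (A1) and 2,3-dimethoxy-1,4-benzoquinone (A2) would combine under a TADDOL complex of TiCl2(OiPr)2. Chromene C3 attacks an unsubstituted quinone carbon and the adjacent carbonyl oxygen traps the C4 cation, giving the cis-pterocarpan A3. Hydrogenolysis of the benzylic C4–O bond and mild oxidation would then give 19.
- Merits: it is by far the shortest road, about five operations including the making of A1. The quinone is itself a building block, so the ring B oxidation pattern costs nothing, and A2 is symmetric, so there is no regiochemical question.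
- Weak points: enantioselectivity in this reaction family depends on two-point binding of an alkoxyquinone and varies with the quinone. A2 carries two donor groups and is a weak electrophile. A1 is an acid-labile electron-rich styrene that can oligomerise or give [2+2] adducts. The chiral Lewis acid is normally used in stoichiometric amount. Only C3 survives the hydrogenolysis, so the outcome rests on one facial selectivity that cannot be corrected later.
- Comparison: in step count this road is clearly better. The chosen plan sets against it a stereocentre fixed by a well-understood deprotonation and stereospecific shifts, and a ring B that stays aromatic until the last step.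

**Alternative 2:** The cut is C4–C4a with delivery of hydrogen to C3. The bromoaryl 2-arylallyl ether A4 would be treated with a chiral bisphosphine-ligated CuH and a Pd(OAc)2-derived catalyst. CuH adds hydrogen to C3 and copper to the terminal carbon, the alkylcopper is transferred to the arylpalladium bromide on ring A, and reductive elimination closes the pyran ring to chroman A5. Acetal cleavage and phenol oxidation would follow.
- Merits: ring and stereocentre are made in one step with catalytic chirality, and the endgame is two steps, shorter than here.
- Weak points: the ring-closing variant is not an established reaction. The alkene is 1,1-disubstituted, carries an ortho-substituted aryl group, and has an allylic aryloxy group that zerovalent palladium can ionise or CuH can reduce. Facial discrimination between the aryl group and CH2OAr is uncertain. The electron-rich aryl bromide adds slowly to palladium. A4 itself needs a multistep synthesis of a 2-arylallyl electrophile.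
- Comparison: if the key step worked it would match or beat the chosen plan in length and use less chiral material. The chosen plan uses a stoichiometric diamine, but every event in it belongs to a known reaction type.

**Alternative 3:** The cuts are C3–C4 and O1–C2. Base releases the ortho-quinone methide A7 from sulfone A6. The diarylprolinol silyl ether enamine of arylacetaldehyde A8 attacks the methide carbon, and the phenoxide closes onto the aldehyde carbon to give lactol A9. Lactol reduction, debenzylation and phenol oxidation would follow.
- Merits: it is metal-free and catalytic, belongs to a precedented reaction class for aliphatic aldehydes, and forms the chroman ring and C3 together.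
- Weak points: in A9, and in its open hydroxy-aldehyde form, C3 is alpha to an aldehyde and benzylic to ring B, so it can racemise under the basic conditions that generate A7. A8 is prone to self-condensation. The donor-substituted, methide-unsubstituted A7 is short-lived and can oligomerise. Lewis-acidic lactol reduction passes through an oxocarbenium ion that can lose the C3 proton.
- Comparison: length is similar and the chirality source is catalytic, which is an advantage. The chosen plan sets against it a C3 that is never next to a carbonyl group until the last step.

Key step: step 7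

Remark on the chemistry: the structure to be made is (S) at C3 (C2 outranks the quinone carbon, which outranks C4). Since (−)-sparteine removes the pro-S proton of alkyl carbamates and would lead to the (R) series, (+)-sparteine is used and is taken as a purchasable diamine. Compounds 1, 7 and 10 are catalogue chemicals.

## Route

Step 1
Reactants: 1 2-hydroxy-4,5-dimethoxybenzaldehyde
Product: 2 4,5-dimethoxy-2-(triisopropylsilyloxy)benzaldehyde
Conditions: TIPSCl, imidazole, DMF, rt
Reagents that add atoms: triisopropylsilyl chloride, CC(C)[Si](Cl)(C(C)C)C(C)C
Why: Silyl ether formation at the phenol; imidazole in DMF silylates even the hydrogen-bonded salicylaldehyde hydroxyl, and the triisopropylsilyl group should withstand ylide, borane and organolithium reagents.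

Step 2
Reactants: 2 4,5-dimethoxy-2-(triisopropylsilyloxy)benzaldehyde
Product: 3 (4,5-dimethoxy-2-vinylphenoxy)triisopropylsilane
Conditions: Ph3PCH3Br, KN(SiMe3)2, THF, 0 °C to rt
Reagents that add atoms: methyltriphenylphosphonium bromide, C[P+](c1ccccc1)(c1ccccc1)c1ccccc1.[Br-]
Why: Wittig methylenation of a non-enolisable aldehyde; the amide base avoids alkoxide that could cleave the aryl silyl ether.

Step 3
Reactants: 3 (4,5-dimethoxy-2-vinylphenoxy)triisopropylsilane
Product: 5 2-[4,5-dimethoxy-2-(triisopropylsilyloxy)phenyl]ethanol, via B-alkyl-9-BBN adduct 4 (not isolated)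
Conditions: 9-BBN, THF, 0 °C to rt; then NaBO3·4H2O, H2O, rt
Reagents that add atoms: sodium perborate tetrahydrate, O.O.O.O.[Na+].[O-]OB=O
Why: Brown hydroboration–oxidation; the bulky dialkylborane places boron on the terminal carbon of the electron-rich styrene, and perborate oxidises the C–B bond at a pH that should spare the aryl silyl ether.

Step 4
Reactants: 5 2-[4,5-dimethoxy-2-(triisopropylsilyloxy)phenyl]ethanol
Product: 6 2-[4,5-dimethoxy-2-(triisopropylsilyloxy)phenyl]ethyl N,N-diisopropylcarbamate
Conditions: iPr2NCOCl, Et3N, CH2Cl2, reflux
Reagents that add atoms: N,N-diisopropylcarbamoyl chloride, CC(C)N(C(C)C)C(Cl)=O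
Why: O-carbamoylation of a primary alcohol; the hindered carbamate is the standard directing and leaving group for alpha-lithiation and resists attack of s-BuLi at its carbonyl.

Step 5
Reactants: 7 2,3-dimethoxyphenol
Product: 8 (2,3-dimethoxyphenoxy)triisopropylsilane
Conditions: TIPSCl, imidazole, DMF, rt
Reagents that add atoms: triisopropylsilyl chloride, CC(C)[Si](Cl)(C(C)C)C(C)C
Why: Silyl ether formation; the bulky group protects the phenol and adds steric bias against borylation at the neighbouring C–H.

Step 6
Reactants: 8 (2,3-dimethoxyphenoxy)triisopropylsilane
Product: 9 2-[3,4-dimethoxy-5-(triisopropylsilyloxy)phenyl]-4,4,5,5-tetramethyl-1,3,2-dioxaborolane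
Conditions: [Ir(OMe)(cod)]2 (cat.), 4,4'-di-tert-butyl-2,2'-bipyridine, B2pin2, cyclohexane, 80 °C
Reagents that add atoms: bis(pinacolato)diboron, CC1(C)OB(OC1(C)C)B1OC(C)(C)C(C)(C)O1
Why: Iridium-catalysed aromatic C–H borylation is sterically controlled, and C5 of this 1,2,3-trisubstituted benzene is the only C–H without an ortho substituent.

Step 7
Reactants: 6 2-[4,5-dimethoxy-2-(triisopropylsilyloxy)phenyl]ethyl N,N-diisopropylcarbamate; 9 2-[3,4-dimethoxy-5-(triisopropylsilyloxy)phenyl]-4,4,5,5-tetramethyl-1,3,2-dioxaborolane; 10 bromochloromethane
Product: 15 2-{(2S)-3-[4,5-dimethoxy-2-(triisopropylsilyloxy)phenyl]-2-[3,4-dimethoxy-5-(triisopropylsilyloxy)phenyl]propyl}-4,4,5,5-tetramethyl-1,3,2-dioxaborolane, via lithiated carbamate 11 (not isolated), via aryl boronate complex 12 (not isolated), via secondary boronic ester 13 (not isolated), via chloromethyl boronate complex 14 (not isolated)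
Conditions: 6 (slight excess), (+)-sparteine, s-BuLi, Et2O, −78 °C; 9, −78 °C then reflux; 10, n-BuLi, −78 °C to rt
Reagents that add atoms: none
Why: s-BuLi/(+)-sparteine, pre-complexed to the carbamate carbonyl, removes the pro-R proton next to oxygen to give the chelated, configurationally stable organolithium 11, which adds to the unhindered boron of 9 with retention to form boronate 12. On warming, the electron-rich ring B aryl group migrates from boron to carbon antiperiplanar to the departing carbamate (stereoinvertive 1,2-metallate rearrangement, C3–C1'), giving benzylic boronic ester 13. Chloromethyllithium, made at −78 °C from 10 and n-BuLi, then forms boronate 14, in which C3 migrates with retention and displaces chloride (Matteson homologation, C2–C3). The closest known reaction type is the lithiation–borylation of sparteine-lithiated primary alkyl carbamates with arylboronic pinacol esters followed by in situ Matteson homologation. No ring is closed in this step. The single new stereocentre, C3, is set by the diamine-controlled enantiotopic deprotonation and carried through retention at boron capture, inversion in the aryl shift and retention in the homologation, so (+)-sparteine should give (S)-15. The step needs alpha-lithiation to win over benzylic and ring A deprotonation; the proximity effect of the carbamate, the −78 °C/Et2O regime, the three donor oxygens that lower benzylic acidity and the bulky silyl ether beside the most acidic ring C–H should secure this. Single homologation is expected because 14 rearranges only on warming, after excess carbenoid has decomposed.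

Step 8
Reactants: 15 2-{(2S)-3-[4,5-dimethoxy-2-(triisopropylsilyloxy)phenyl]-2-[3,4-dimethoxy-5-(triisopropylsilyloxy)phenyl]propyl}-4,4,5,5-tetramethyl-1,3,2-dioxaborolane
Product: 16 (2S)-3-[4,5-dimethoxy-2-(triisopropylsilyloxy)phenyl]-2-[3,4-dimethoxy-5-(triisopropylsilyloxy)phenyl]propan-1-ol
Conditions: NaBO3·4H2O, THF/H2O, rt
Reagents that add atoms: sodium perborate tetrahydrate, O.O.O.O.[Na+].[O-]OB=O
Why: Oxidation of a primary alkylboronic ester by 1,2-shift of C2 from boron to oxygen; C3 is not involved, and the mild perborate should leave both aryl silyl ethers in place so that no phenoxide meets the oxidant.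

Step 9
Reactants: 16 (2S)-3-[4,5-dimethoxy-2-(triisopropylsilyloxy)phenyl]-2-[3,4-dimethoxy-5-(triisopropylsilyloxy)phenyl]propan-1-ol
Product: 17 (2S)-3-(2-hydroxy-4,5-dimethoxyphenyl)-2-(3-hydroxy-4,5-dimethoxyphenyl)propan-1-ol
Conditions: TBAF, AcOH, THF, 0 °C, under argon
Reagents that add atoms: none
Why: Fluoride cleavage of both aryl silyl ethers; acetic acid buffering and exclusion of air keep the electron-rich ring A phenol from oxidising as its phenoxide.

Step 10
Reactants: 17 (2S)-3-(2-hydroxy-4,5-dimethoxyphenyl)-2-(3-hydroxy-4,5-dimethoxyphenyl)propan-1-ol
Product: 18 5-[(3S)-6,7-dimethoxychroman-3-yl]-2,3-dimethoxyphenol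
Conditions: PPh3, DIAD, THF (high dilution), 0 °C to rt
Reagents that add atoms: none
Why: Intramolecular Mitsunobu etherification (6-exo-tet) at the primary carbon C2; only the ring A phenol can reach the activated alcohol, the meta-placed ring B phenol can react only between molecules, which dilution suppresses, and C3 is untouched.

Step 11
Reactants: 18 5-[(3S)-6,7-dimethoxychroman-3-yl]-2,3-dimethoxyphenol
Product: 19 5-[(3S)-6,7-dimethoxychroman-3-yl]-2,3-dimethoxy-1,4-benzoquinone
Conditions: (KSO3)2NO, KH2PO4, H2O/acetone, 0 °C to rt
Reagents that add atoms: potassium nitrosodisulfonate (Fremy's salt), [K+].[K+].[O]N(S(=O)(=O)[O-])S(=O)(=O)[O-]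
Why: Teuber oxidation; the nitroxyl radical abstracts the phenolic hydrogen and a second equivalent adds at the free para carbon to give the para-quinone, ring A has no free hydroxyl and should stay intact, and the buffered medium should keep the C3–H from enolising.

## Compound list

1 | 2-hydroxy-4,5-dimethoxybenzaldehyde | COc1cc(O)c(C=O)cc1OC | starting material
2 | 4,5-dimethoxy-2-(triisopropylsilyloxy)benzaldehyde | COc1cc(O[Si](C(C)C)(C(C)C)C(C)C)c(C=O)cc1OC | intermediate
3 | (4,5-dimethoxy-2-vinylphenoxy)triisopropylsilane | COc1cc(O[Si](C(C)C)(C(C)C)C(C)C)c(C=C)cc1OC | intermediate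
4 | 9-{2-[4,5-dimethoxy-2-(triisopropylsilyloxy)phenyl]ethyl}-9-borabicyclo[3.3.1]nonane | COc1cc(O[Si](C(C)C)(C(C)C)C(C)C)c(CCB2C3CCCC2CCC3)cc1OC | intermediate
5 | 2-[4,5-dimethoxy-2-(triisopropylsilyloxy)phenyl]ethanol | COc1cc(O[Si](C(C)C)(C(C)C)C(C)C)c(CCO)cc1OC | intermediate
6 | 2-[4,5-dimethoxy-2-(triisopropylsilyloxy)phenyl]ethyl N,N-diisopropylcarbamate | CC(C)N(C(C)C)C(=O)OCCc1cc(OC)c(OC)cc1O[Si](C(C)C)(C(C)C)C(C)C | intermediate
7 | 2,3-dimethoxyphenol | COc1cccc(O)c1OC | starting material
8 | (2,3-dimethoxyphenoxy)triisopropylsilane | COc1cccc(O[Si](C(C)C)(C(C)C)C(C)C)c1OC | intermediate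
9 | 2-[3,4-dimethoxy-5-(triisopropylsilyloxy)phenyl]-4,4,5,5-tetramethyl-1,3,2-dioxaborolane | COc1cc(B2OC(C)(C)C(C)(C)O2)cc(O[Si](C(C)C)(C(C)C)C(C)C)c1OC | intermediate
10 | bromochloromethane | ClCBr | starting material
11 | (1R)-1-lithio-2-[4,5-dimethoxy-2-(triisopropylsilyloxy)phenyl]ethyl N,N-diisopropylcarbamate, (+)-sparteine-bound in the flask | CC(C)N(C(C)C)C(=O)O[C@H]([Li])Cc1cc(OC)c(OC)cc1O[Si](C(C)C)(C(C)C)C(C)C | intermediate
12 | lithium boronate complex of 9 with the (1R)-carbamoyloxyalkyl group of 11 on boron | CC(C)N(C(C)C)C(=O)O[C@H]([B-]1(OC(C)(C)C(C)(C)O1)c1cc(OC)c(OC)c(O[Si](C(C)C)(C(C)C)C(C)C)c1)Cc1cc(OC)c(OC)cc1O[Si](C(C)C)(C(C)C)C(C)C.[Li+] | intermediate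
13 | 2-{(1S)-2-[4,5-dimethoxy-2-(triisopropylsilyloxy)phenyl]-1-[3,4-dimethoxy-5-(triisopropylsilyloxy)phenyl]ethyl}-4,4,5,5-tetramethyl-1,3,2-dioxaborolane | CC1(C)OB(OC1(C)C)[C@H](c1cc(OC)c(OC)c(O[Si](C(C)C)(C(C)C)C(C)C)c1)Cc1cc(OC)c(OC)cc1O[Si](C(C)C)(C(C)C)C(C)C | intermediate
14 | lithium (chloromethyl)boronate complex of 13, (S) at carbon | ClC[B-]1(OC(C)(C)C(C)(C)O1)[C@H](c1cc(OC)c(OC)c(O[Si](C(C)C)(C(C)C)C(C)C)c1)Cc1cc(OC)c(OC)cc1O[Si](C(C)C)(C(C)C)C(C)C.[Li+] | intermediate
15 | 2-{(2S)-3-[4,5-dimethoxy-2-(triisopropylsilyloxy)phenyl]-2-[3,4-dimethoxy-5-(triisopropylsilyloxy)phenyl]propyl}-4,4,5,5-tetramethyl-1,3,2-dioxaborolane | CC1(C)OB(C[C@H](c2cc(OC)c(OC)c(O[Si](C(C)C)(C(C)C)C(C)C)c2)Cc2cc(OC)c(OC)cc2O[Si](C(C)C)(C(C)C)C(C)C)OC1(C)C | intermediate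
16 | (2S)-3-[4,5-dimethoxy-2-(triisopropylsilyloxy)phenyl]-2-[3,4-dimethoxy-5-(triisopropylsilyloxy)phenyl]propan-1-ol | OC[C@H](c1cc(OC)c(OC)c(O[Si](C(C)C)(C(C)C)C(C)C)c1)Cc1cc(OC)c(OC)cc1O[Si](C(C)C)(C(C)C)C(C)C | intermediate
17 | (2S)-3-(2-hydroxy-4,5-dimethoxyphenyl)-2-(3-hydroxy-4,5-dimethoxyphenyl)propan-1-ol | OC[C@H](c1cc(OC)c(OC)c(O)c1)Cc1cc(OC)c(OC)cc1O | intermediate
18 | 5-[(3S)-6,7-dimethoxychroman-3-yl]-2,3-dimethoxyphenol | COc1cc([C@H]2COc3cc(OC)c(OC)cc3C2)cc(O)c1OC | intermediate
19 | 5-[(3S)-6,7-dimethoxychroman-3-yl]-2,3-dimethoxy-1,4-benzoquinone | COC1=C(OC)C(=O)C([C@H]2COc3cc(OC)c(OC)cc3C2)=CC1=O | target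

## Step count and risks

Total: 11 steps. Longest linear sequence: 9 steps (steps 1–4 and 7–11); the ring B branch is 2 steps (5 and 6).

**Step 7 (key step).**
- What may go wrong: deprotonation by s-BuLi at the wrong site. The candidates are the benzylic C–H bonds beta to the carbamate oxygen (followed by loss of the carbamate) and the ring A C–H between the silyloxy and methoxy groups.
- Also possible in the second half: sluggish aryl migration from the carbamate-derived boronate, or consumption of chloromethyllithium by the lithium carbamate and diamine carried through the one-pot sequence.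
- Fallback: the C3–B carbon is made by a palladium-catalysed enantioselective conjunctive cross-coupling, which keeps the same boron-to-carbon shift of ring B but needs no organolithium base near ring A. It sets out from 2 and 9.
  - Baeyer–Villiger oxidation of 2 (mCPBA, CH2Cl2) would give 4,5-dimethoxy-2-(triisopropylsilyloxy)phenyl formate F1.
  - Methanolysis (KHCO3, MeOH) would give 4,5-dimethoxy-2-(triisopropylsilyloxy)phenol F2.
  - Triflation (Tf2O, pyridine) would give 4,5-dimethoxy-2-(triisopropylsilyloxy)phenyl trifluoromethanesulfonate F3.
  - CH2=CHLi added to 9 would give the lithium vinylboronate complex F4.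
  - F4 with F3, Pd(OAc)2 and the appropriate enantiomer of MandyPhos should give 13: ring B shifts from boron to the alpha carbon while the ring A arylpalladium adds to the beta carbon.
  - The route is rejoined at 13, which is homologated with 10 and n-BuLi to 15 as in the second half of step 7.

**Step 10.**
- What may go wrong: etherification between molecules through the ring B phenol, and air oxidation of the electron-rich ring A phenol while triol 17 is handled.
- Fallback: it sets out from 16 and bypasses 17. Mesylation (MsCl, Et3N, CH2Cl2) would give (2S)-3-[4,5-dimethoxy-2-(triisopropylsilyloxy)phenyl]-2-[3,4-dimethoxy-5-(triisopropylsilyloxy)phenyl]propyl methanesulfonate F5. TBAF in dilute THF should then release the ring A phenoxide next to the electrophile, so that it closes the ring by intramolecular displacement as soon as it forms. The route is rejoined at 18.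

**Step 11.**
- What may go wrong: slow attack at the para carbon, which is flanked by a methoxy group and the secondary alkyl group, leading to ortho oxidation or incomplete conversion. Longer exposure also risks loss of configuration at C3 through quinone–quinone methide tautomerism.
- Fallback: ionic para-hydroxylation followed by a separate mild oxidation, setting out from 18.
  - Elbs oxidation (K2S2O8, aqueous NaOH) would give potassium 2-[(3S)-6,7-dimethoxychroman-3-yl]-4-hydroxy-5,6-dimethoxyphenyl sulfate F6.
  - Acid hydrolysis would give 5-[(3S)-6,7-dimethoxychroman-3-yl]-2,3-dimethoxybenzene-1,4-diol F7.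
  - Ag2O in ether should oxidise F7 under neutral conditions, rejoining the route at 19.

**Step 2.**
- What may go wrong: oligomerisation of the electron-rich ortho-silyloxystyrene 3 during isolation, or partial desilylation under the basic ylide conditions.
- Fallback: the one-carbon homologation is done through an epoxide, setting out from 2. Corey–Chaykovsky methylenation (trimethylsulfonium iodide, NaH, DMSO/THF) would give 2-[4,5-dimethoxy-2-(triisopropylsilyloxy)phenyl]oxirane F8. Hydrogenolysis of its benzylic C–O bond (H2, Pd/C, EtOAc, trace Et3N) should give the primary alcohol, rejoining the route at 5 and bypassing 3 and 4.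

## Further compounds

F1 | step 7 | 4,5-dimethoxy-2-(triisopropylsilyloxy)phenyl formate | COc1cc(OC=O)c(O[Si](C(C)C)(C(C)C)C(C)C)cc1OC
F2 | step 7 | 4,5-dimethoxy-2-(triisopropylsilyloxy)phenol | COc1cc(O)c(O[Si](C(C)C)(C(C)C)C(C)C)cc1OC
F3 | step 7 | 4,5-dimethoxy-2-(triisopropylsilyloxy)phenyl trifluoromethanesulfonate | COc1cc(OS(=O)(=O)C(F)(F)F)c(O[Si](C(C)C)(C(C)C)C(C)C)cc1OC
F4 | step 7 | lithium vinylboronate complex of 9 | [Li+].C=C[B-]1(OC(C)(C)C(C)(C)O1)c1cc(OC)c(OC)c(O[Si](C(C)C)(C(C)C)C(C)C)c1
F5 | step 10 | (2S)-3-[4,5-dimethoxy-2-(triisopropylsilyloxy)phenyl]-2-[3,4-dimethoxy-5-(triisopropylsilyloxy)phenyl]propyl methanesulfonate | CS(=O)(=O)OC[C@H](c1cc(OC)c(OC)c(O[Si](C(C)C)(C(C)C)C(C)C)c1)Cc1cc(OC)c(OC)cc1O[Si](C(C)C)(C(C)C)C(C)C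
F6 | step 11 | potassium 2-[(3S)-6,7-dimethoxychroman-3-yl]-4-hydroxy-5,6-dimethoxyphenyl sulfate | COc1c(OC)c(OS(=O)(=O)[O-])c([C@H]2COc3cc(OC)c(OC)cc3C2)cc1O.[K+]
F7 | step 11 | 5-[(3S)-6,7-dimethoxychroman-3-yl]-2,3-dimethoxybenzene-1,4-diol | COc1c(OC)c(O)c([C@H]2COc3cc(OC)c(OC)cc3C2)cc1O
F8 | step 2 | 2-[4,5-dimethoxy-2-(triisopropylsilyloxy)phenyl]oxirane (racemic) | COc1cc(O[Si](C(C)C)(C(C)C)C(C)C)c(C2CO2)cc1OC
A1 | alternative 1 | 6,7-dimethoxy-2H-chromene | COc1cc2c(cc1OC)OCC=C2
A2 | alternative 1 | 2,3-dimethoxy-1,4-benzoquinone | COC1=C(OC)C(=O)C=CC1=O
A3 | alternative 1 | cis-8-hydroxy-2,3,9,10-tetramethoxypterocarpan | COc1c(OC)c(O)cc2c1O[C@@H]1c3cc(OC)c(OC)cc3OC[C@H]21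
A4 | alternative 2 | 1-bromo-2-({2-[3,4-dimethoxy-2-(methoxymethoxy)phenyl]prop-2-en-1-yl}oxy)-4,5-dimethoxybenzene | COCOc1c(C(=C)COc2cc(OC)c(OC)cc2Br)ccc(OC)c1OC
A5 | alternative 2 | 3-[3,4-dimethoxy-2-(methoxymethoxy)phenyl]-6,7-dimethoxychroman, C3 as in 19 | COCOc1c([C@H]2COc3cc(OC)c(OC)cc3C2)ccc(OC)c1OC
A6 | alternative 3 | 4,5-dimethoxy-2-[(4-methylphenyl)sulfonylmethyl]phenol | COc1cc(O)c(CS(=O)(=O)c2ccc(C)cc2)cc1OC
A7 | alternative 3 | 3,4-dimethoxy-6-methylenecyclohexa-2,4-dien-1-one | C=C1C=C(OC)C(OC)=CC1=O
A8 | alternative 3 | 2-[2-(benzyloxy)-3,4-dimethoxyphenyl]acetaldehyde | COc1ccc(CC=O)c(OCc2ccccc2)c1OC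
A9 | alternative 3 | 3-[2-(benzyloxy)-3,4-dimethoxyphenyl]-6,7-dimethoxychroman-2-ol, C3 as in 19 and lactol carbon either | COc1ccc([C@H]2C(O)Oc3cc(OC)c(OC)cc3C2)c(OCc2ccccc2)c1OC
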